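**Retrosynthetic overview**
1. The target is a furofuran with an exo guaiacyl group at C7 and an endo syringyl group at C7' that carries a threo (7''R,8''R) arylglycerol ether. It is reached by global desilylation after reductive closure of ring B (O–C7'–C8'–C8–C9) onto an aryl ketone.
2. Ring A (O–C7–C8–C8'–C9') is closed in the key step by forming its O–CH2 bond at C9'. A 1-arylcyclopropanol is opened oxidatively under copper catalysis (strain release) and the resulting homoenolate is coupled with the C7 hydroxyl; the same event unveils the C7' ketone needed for ring B.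
3. Enabling feature: in ring A the CH2 (C9') stands 1,3 to the oxygen-bearing benzylic carbon C7' of ring B through the ring-fusion carbon C8'. This O–CH2–CH–C(Ar)–O unit is a β-alkoxy aryl ketone in disguise, i.e. a 1-arylcyclopropan-1-ol made of C7', C8' and C9' with a hydroxyl (on C7) placed to form a five-membered ring.
4. The hydroxycyclopropanol comes from a hydroxyl-directed Kulinkovich coupling of a homoallylic alcohol (fragment 1, from vanillin by an Evans crotonate-imide aldol) with an aryl methyl ester (fragment 2).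
5. Fragment 2 already carries the glycerol ether, built from methyl syringate and syringaldehyde by an Evans glycolate aldol. Ring order: cyclopropane, then ring A, then ring B.

Key step: step 13

Remark on the chemistry: locants follow lignan usage (C7/C7' benzylic, C8/C8' ring fusion, C9/C9' CH2O, C7''–C9'' glycerol chain). The Kulinkovich step is assumed to give the trans-1,2-disubstituted cyclopropanol; its carbinol configuration is immaterial because step 13 erases it.

**Fragment 1**

Step 1
Reactants: 1 vanillin (4-hydroxy-3-methoxybenzaldehyde)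
Product: 2 3-methoxy-4-[(triisopropylsilyl)oxy]benzaldehyde
Conditions: TIPSCl, imidazole, DMF, rt
Reagents that add atoms: triisopropylsilyl chloride, CC(C)[Si](Cl)(C(C)C)C(C)C
Why: Imidazole-promoted O-silylation of the phenol; the bulky silyl ether should tolerate the organometallic, hydride and Lewis-acid steps ahead and falls to fluoride at the end.

Step 2
Reactants: 3 (R)-4-benzyl-1,3-oxazolidin-2-one; 4 (E)-but-2-enoic anhydride (crotonic anhydride)
Product: 5 (R)-4-benzyl-3-[(E)-but-2-enoyl]-1,3-oxazolidin-2-one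
Conditions: LiCl, Et3N, THF, −20 °C to rt
Reagents that add atoms: none
Why: N-acylation of the oxazolidinone by the anhydride under LiCl/Et3N activation, mild enough to leave the crotonyl double bond in place.

Step 3
Reactants: 5 (R)-4-benzyl-3-[(E)-but-2-enoyl]-1,3-oxazolidin-2-one; 2 3-methoxy-4-[(triisopropylsilyl)oxy]benzaldehyde
Product: 7 (4R)-4-benzyl-3-[(2R)-2-{(R)-hydroxy[3-methoxy-4-(triisopropylsilyloxy)phenyl]methyl}but-3-enoyl]-1,3-oxazolidin-2-one, via dibutylboron dienolate 6 (not isolated)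
Conditions: Bu2BOTf, Et3N, CH2Cl2, −78 °C; then 2, −78 to 0 °C; H2O2, pH 7 buffer, MeOH
Reagents that add atoms: none
Why: Evans aldol of a crotonate imide: soft enolization gives the (Z)-dienol borinate, which reacts at its α-carbon through a Zimmerman–Traxler chair on the face away from the benzyl group, so the (R)-auxiliary should set the syn pair C7 (R) and the vinyl-bearing C8.

Step 4
Reactants: 7 aldol adduct
Product: 8 (1R,2S)-2-ethenyl-1-[3-methoxy-4-(triisopropylsilyloxy)phenyl]propane-1,3-diol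
Conditions: LiBH4, MeOH (1 equiv), THF, 0 °C
Reagents that add atoms: none
Why: Reductive cleavage of the N-acyl oxazolidinone by borohydride gives the primary alcohol (C9) without touching the two stereocentres or the terminal alkene.

Step 5
Reactants: 8 diol
Product: 9 (1R,2S)-2-{[(tert-butyldimethylsilyl)oxy]methyl}-1-[3-methoxy-4-(triisopropylsilyloxy)phenyl]but-3-en-1-ol (fragment 1)
Conditions: TBSCl, imidazole, CH2Cl2, 0 °C
Reagents that add atoms: tert-butyldimethylsilyl chloride, CC(C)(C)[Si](C)(C)Cl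
Why: Selective silylation on steric grounds: the primary hydroxyl should react much faster than the hindered secondary benzylic one, which stays free as directing group and later nucleophile.

**Fragment 2**

Step 6
Reactants: 10 (S)-4-benzyl-1,3-oxazolidin-2-one; 11 bromoacetyl bromide
Product: 13 (S)-4-benzyl-3-(bromoacetyl)-1,3-oxazolidin-2-one, via N-lithio oxazolidinone 12 (not isolated)
Conditions: n-BuLi, THF, −78 °C; then 11, −78 °C
Reagents that add atoms: none
Why: N-acylation of the lithiated oxazolidinone by the acid bromide, which is far more electrophilic than the alkyl bromide end.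

Step 7
Reactants: 13 (S)-4-benzyl-3-(bromoacetyl)-1,3-oxazolidin-2-one; 14 methyl syringate (methyl 4-hydroxy-3,5-dimethoxybenzoate)
Product: 15 methyl 4-{2-[(4S)-4-benzyl-2-oxo-1,3-oxazolidin-3-yl]-2-oxoethoxy}-3,5-dimethoxybenzoate
Conditions: K2CO3, acetone, rt
Reagents that add atoms: none
Why: Williamson ether synthesis at an activated α-halo carbonyl carbon, which should also work for the hindered 2,6-dimethoxyphenoxide; the weak base leaves imide and methyl ester intact.

Step 8
Reactants: 16 syringaldehyde (4-hydroxy-3,5-dimethoxybenzaldehyde)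
Product: 17 3,5-dimethoxy-4-[(triisopropylsilyl)oxy]benzaldehyde
Conditions: TIPSCl, imidazole, DMAP (cat.), DMF, 40 °C
Reagents that add atoms: triisopropylsilyl chloride, CC(C)[Si](Cl)(C(C)C)C(C)C
Why: O-silylation of the flanked phenol, giving the same fluoride-labile protection as in fragment 1.

Step 9
Reactants: 15 aryloxyacetyl imide; 17 3,5-dimethoxy-4-[(triisopropylsilyl)oxy]benzaldehyde
Product: 19 methyl 4-{[(1R,2S)-3-[(4S)-4-benzyl-2-oxo-1,3-oxazolidin-3-yl]-1-[3,5-dimethoxy-4-(triisopropylsilyloxy)phenyl]-1-hydroxy-3-oxopropan-2-yl]oxy}-3,5-dimethoxybenzoate, via dibutylboron Z-enolate 18 (not isolated)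
Conditions: Bu2BOTf, Et3N, CH2Cl2, −78 to 0 °C; then 17, −78 to 0 °C; H2O2, pH 7 buffer, MeOH
Reagents that add atoms: none
Why: Evans glycolate aldol: the (Z)-boron enolate of the aryloxyacetyl imide adds through a Zimmerman–Traxler chair on the face away from the benzyl group of the (S)-auxiliary, which should give the syn (threo) adduct and set both C7'' and C8''.

Step 10
Reactants: 19 glycolate aldol adduct
Product: 20 methyl 4-{[(1R,2R)-1-[3,5-dimethoxy-4-(triisopropylsilyloxy)phenyl]-1,3-dihydroxypropan-2-yl]oxy}-3,5-dimethoxybenzoate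
Conditions: NaBH4, THF/H2O (4:1), 0 °C to rt
Reagents that add atoms: none
Why: Chemoselective borohydride reduction of the activated imide carbonyl to the primary alcohol with release of the auxiliary; the electron-rich methyl benzoate should be inert.

Step 11
Reactants: 20 diol ester
Product: 21 methyl 4-({(4R,5R)-2,2-di-tert-butyl-4-[3,5-dimethoxy-4-(triisopropylsilyloxy)phenyl]-1,3,2-dioxasilinan-5-yl}oxy)-3,5-dimethoxybenzoate (fragment 2)
Conditions: tBu2Si(OTf)2, 2,6-lutidine, CH2Cl2, 0 °C
Reagents that add atoms: di-tert-butylsilyl bis(trifluoromethanesulfonate), CC(C)(C)[Si](OS(=O)(=O)C(F)(F)F)(OS(=O)(=O)C(F)(F)F)C(C)(C)C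
Why: Silylene formation across the 1,3-diol gives a six-membered ring that masks both hydroxyls with one group removable by fluoride together with the aryl silyl ethers.

**Coupling and endgame**

Step 12
Reactants: 21 fragment 2 (aryl methyl ester); 9 fragment 1 (homoallylic alcohol, 1.5 equiv)
Product: 22 (1R,2R)-2-[(2S,3R)-1-{[tert-butyldimethylsilyl]oxy}-3-hydroxy-3-[3-methoxy-4-(triisopropylsilyloxy)phenyl]propan-2-yl]-1-aryl-cyclopropan-1-ol (aryl = the 3,5-dimethoxy-4-silylene-glyceryloxy-phenyl group of 21; aryl and side chain trans on the ring)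
Conditions: Ti(OiPr)4 (1.5 equiv), c-C5H9MgCl (4.5 equiv, slow addition), THF, rt
Reagents that add atoms: none
Why: Hydroxyl-directed Kulinkovich cyclopropanation (ligand-exchange variant): the titanium alkoxide of 9 takes over the titanacyclopropane from cyclopentene, the tethered titanacycle inserts the ester and closes to the cyclopropanol; the allylic CH2OTBS group should sit exo on the chelate ring so that its substituents alternate trans, and C–C bond formation at the ring CH goes with retention, which sets the future C8' with the carbinol carbon syn to C9.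

Step 13
Reactants: 22 hydroxycyclopropanol
Product: 23 [(3S,4S,5R)-4-{[(tert-butyldimethylsilyl)oxy]methyl}-5-[3-methoxy-4-(triisopropylsilyloxy)phenyl]oxolan-3-yl](aryl)methanone (aryl as in 21)
Conditions: Cu(OTf)2 (20 mol %), 2,2'-bipyridine (22 mol %), O2 (1 atm), MeCN, rt
Reagents that add atoms: none
Why: The divalent copper salt binds the tertiary cyclopropanol oxygen, and β-carbon elimination, driven by release of the ring strain, cleaves the less substituted C(OH)–CH2 bond to give a primary alkylcopper homoenolate of the aryl ketone; the C7 alkoxide binds the same metal, oxidation to trivalent copper and C(sp3)–O reductive elimination form the O–CH2 bond, and O2 returns monovalent copper to the divalent state. The closest known reaction type is the copper-catalysed oxidative ring-opening cyclization of hydroxy-tethered cyclopropanols to 3-acyl tetrahydrofurans. Ring A closes as a five-membered ring in a 5-exo-tet sense at the methylene carbon, through a six-membered copper alkoxide–alkyl chelate. No new stereocentre is made: the CH2 is achiral, C7 keeps its aldol-derived configuration because its C–O bond is never broken (this is why the guaiacyl group ends up exo), and C8' is carried over from the cyclopropane CH, which takes no part in the cleavage. The step needs opening toward CH2 (secured by the preference of β-carbon elimination for the less hindered ring bond), use of the C7 hydroxyl alone as nucleophile (the C9 oxygen is blocked as its TBS ether) and no epimerization of the new α-keto centre C8' (neutral conditions at rt).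

Step 14
Reactants: 23 tetrahydrofuranyl aryl ketone
Product: 24 (1R,3aS,4S,6aS)-1-[3-methoxy-4-(triisopropylsilyloxy)phenyl]-4-(aryl)tetrahydro-1H,3H-furo[3,4-c]furan (aryl as in 21; fully silylated target)
Conditions: Et3SiH (3 equiv), TMSOTf (0.3 equiv), CH2Cl2, −78 to −50 °C; Et3N quench
Reagents that add atoms: none
Why: Reductive etherification: the silyl triflate activates the aryl ketone, the C9 silyl ether oxygen adds (5-exo-trig) and loss of disiloxane gives an aryl-stabilized bicyclic oxocarbenium ion that can only be cis-fused; Et3SiH should attack its convex face, which pushes the aryl group endo and sets C7' as S.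

Step 15
Reactants: 24 fully silylated target
Product: 25 target, 4-[(1R,3aS,4S,6aS)-4-(4-{[(1R,2R)-1,3-dihydroxy-1-(4-hydroxy-3,5-dimethoxyphenyl)propan-2-yl]oxy}-3,5-dimethoxyphenyl)tetrahydro-1H,3H-furo[3,4-c]furan-1-yl]-2-methoxyphenol
Conditions: TBAF, AcOH (1:1), THF, 0 °C to rt
Reagents that add atoms: none
Why: Fluoride-mediated desilylation cleaves both aryl silyl ethers and the silylene in one operation; the acetic acid buffer keeps the freed phenols protonated, so the endo benzylic ether and the benzylic alcohol see neither strong base nor acid.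

**Compound list**
1 | vanillin | COc1cc(C=O)ccc1O | starting material
2 | 3-methoxy-4-[(triisopropylsilyl)oxy]benzaldehyde | COc1cc(C=O)ccc1O[Si](C(C)C)(C(C)C)C(C)C | intermediate
3 | (R)-4-benzyl-1,3-oxazolidin-2-one | O=C1N[C@H](Cc2ccccc2)CO1 | starting material
4 | (E)-but-2-enoic anhydride | C/C=C/C(=O)OC(=O)/C=C/C | starting material
5 | (R)-4-benzyl-3-[(E)-but-2-enoyl]-1,3-oxazolidin-2-one | C/C=C/C(=O)N1[C@H](Cc2ccccc2)COC1=O | intermediate
6 | dibutylboron (Z)-dienolate of 5 | C=C/C=C(\OB(CCCC)CCCC)N1[C@H](Cc2ccccc2)COC1=O | intermediate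
7 | (4R)-4-benzyl-3-[(2R)-2-{(R)-hydroxy[3-methoxy-4-(triisopropylsilyloxy)phenyl]methyl}but-3-enoyl]-1,3-oxazolidin-2-one | C=C[C@H]([C@@H](O)c1ccc(O[Si](C(C)C)(C(C)C)C(C)C)c(OC)c1)C(=O)N1[C@H](Cc2ccccc2)COC1=O | intermediate
8 | (1R,2S)-2-ethenyl-1-[3-methoxy-4-(triisopropylsilyloxy)phenyl]propane-1,3-diol | C=C[C@H]([C@@H](O)c1ccc(O[Si](C(C)C)(C(C)C)C(C)C)c(OC)c1)CO | intermediate
9 | (1R,2S)-2-{[(tert-butyldimethylsilyl)oxy]methyl}-1-[3-methoxy-4-(triisopropylsilyloxy)phenyl]but-3-en-1-ol | C=C[C@H]([C@@H](O)c1ccc(O[Si](C(C)C)(C(C)C)C(C)C)c(OC)c1)CO[Si](C)(C)C(C)(C)C | intermediate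
10 | (S)-4-benzyl-1,3-oxazolidin-2-one | O=C1N[C@@H](Cc2ccccc2)CO1 | starting material
11 | bromoacetyl bromide | BrCC(Br)=O | starting material
12 | N-lithio-(S)-4-benzyl-1,3-oxazolidin-2-one | [Li]N1[C@@H](Cc2ccccc2)COC1=O | intermediate
13 | (S)-4-benzyl-3-(bromoacetyl)-1,3-oxazolidin-2-one | BrCC(=O)N1[C@@H](Cc2ccccc2)COC1=O | intermediate
14 | methyl syringate | COC(=O)c1cc(OC)c(O)c(OC)c1 | starting material
15 | methyl 4-{2-[(4S)-4-benzyl-2-oxo-1,3-oxazolidin-3-yl]-2-oxoethoxy}-3,5-dimethoxybenzoate | COC(=O)c1cc(OC)c(OCC(=O)N2[C@@H](Cc3ccccc3)COC2=O)c(OC)c1 | intermediate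
16 | syringaldehyde | COc1cc(C=O)cc(OC)c1O | starting material
17 | 3,5-dimethoxy-4-[(triisopropylsilyl)oxy]benzaldehyde | COc1cc(C=O)cc(OC)c1O[Si](C(C)C)(C(C)C)C(C)C | intermediate
18 | dibutylboron (Z)-enolate of 15 | COC(=O)c1cc(OC)c(O/C=C(\OB(CCCC)CCCC)N2[C@@H](Cc3ccccc3)COC2=O)c(OC)c1 | intermediate
19 | methyl 4-{[(1R,2S)-3-[(4S)-4-benzyl-2-oxo-1,3-oxazolidin-3-yl]-1-[3,5-dimethoxy-4-(triisopropylsilyloxy)phenyl]-1-hydroxy-3-oxopropan-2-yl]oxy}-3,5-dimethoxybenzoate | COC(=O)c1cc(OC)c(O[C@H](C(=O)N2[C@@H](Cc3ccccc3)COC2=O)[C@H](O)c2cc(OC)c(O[Si](C(C)C)(C(C)C)C(C)C)c(OC)c2)c(OC)c1 | intermediate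
20 | methyl 4-{[(1R,2R)-1-[3,5-dimethoxy-4-(triisopropylsilyloxy)phenyl]-1,3-dihydroxypropan-2-yl]oxy}-3,5-dimethoxybenzoate | COC(=O)c1cc(OC)c(O[C@H](CO)[C@H](O)c2cc(OC)c(O[Si](C(C)C)(C(C)C)C(C)C)c(OC)c2)c(OC)c1 | intermediate
21 | methyl 4-({(4R,5R)-2,2-di-tert-butyl-4-[3,5-dimethoxy-4-(triisopropylsilyloxy)phenyl]-1,3,2-dioxasilinan-5-yl}oxy)-3,5-dimethoxybenzoate | COC(=O)c1cc(OC)c(O[C@@H]2CO[Si](C(C)(C)C)(C(C)(C)C)O[C@@H]2c2cc(OC)c(O[Si](C(C)C)(C(C)C)C(C)C)c(OC)c2)c(OC)c1 | intermediate
22 | (1R,2R)-2-[(2S,3R)-1-(TBS-oxy)-3-hydroxy-3-(3-methoxy-4-TIPS-oxyphenyl)propan-2-yl]-1-(aryl)cyclopropan-1-ol, aryl as in 21 | O[C@]1(c2cc(OC)c(O[C@@H]3CO[Si](C(C)(C)C)(C(C)(C)C)O[C@@H]3c3cc(OC)c(O[Si](C(C)C)(C(C)C)C(C)C)c(OC)c3)c(OC)c2)C[C@@H]1[C@@H](CO[Si](C)(C)C(C)(C)C)[C@@H](O)c1ccc(O[Si](C(C)C)(C(C)C)C(C)C)c(OC)c1 | intermediate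
23 | [(3S,4S,5R)-4-(TBS-oxymethyl)-5-(3-methoxy-4-TIPS-oxyphenyl)oxolan-3-yl](aryl)methanone, aryl as in 21 | COc1cc([C@@H]2OC[C@@H](C(=O)c3cc(OC)c(O[C@@H]4CO[Si](C(C)(C)C)(C(C)(C)C)O[C@@H]4c4cc(OC)c(O[Si](C(C)C)(C(C)C)C(C)C)c(OC)c4)c(OC)c3)[C@H]2CO[Si](C)(C)C(C)(C)C)ccc1O[Si](C(C)C)(C(C)C)C(C)C | intermediate
24 | (1R,3aS,4S,6aS)-1-(3-methoxy-4-TIPS-oxyphenyl)-4-(aryl)tetrahydro-1H,3H-furo[3,4-c]furan, aryl as in 21 | COc1cc([C@@H]2OC[C@@H]3[C@H]2CO[C@@H]3c2cc(OC)c(O[C@@H]3CO[Si](C(C)(C)C)(C(C)(C)C)O[C@@H]3c3cc(OC)c(O[Si](C(C)C)(C(C)C)C(C)C)c(OC)c3)c(OC)c2)ccc1O[Si](C(C)C)(C(C)C)C(C)C | intermediate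
25 | 4-[(1R,3aS,4S,6aS)-4-(4-{[(1R,2R)-1,3-dihydroxy-1-(4-hydroxy-3,5-dimethoxyphenyl)propan-2-yl]oxy}-3,5-dimethoxyphenyl)tetrahydro-1H,3H-furo[3,4-c]furan-1-yl]-2-methoxyphenol | COc1cc([C@@H]2OC[C@@H]3[C@H]2CO[C@@H]3c2cc(OC)c(O[C@H](CO)[C@H](O)c3cc(OC)c(O)c(OC)c3)c(OC)c2)ccc1O | target

**Step count and risks**
Total steps: 15. Longest linear sequence: 9 steps (steps 6, 7, 9, 10, 11, 12, 13, 14, 15).

Most likely to fail:

1. Step 13. The ring opening may leave the organocopper pathway: one-electron opening toward the more substituted ring carbon, capture of the alkyl intermediate by O2, β-hydride loss to the α-methylene ketone, or enolization at C8'. Fallback, a stepwise polar route from 22 back to 23: electrophilic ring-opening iodination of 22 with N-iodosuccinimide (CH2Cl2, 0 °C, dark) should cleave the same less substituted bond and give the β-iodo ketone F1. Ag2O (CH2Cl2, rt) should then close ring A by intramolecular Williamson-type displacement of the primary iodide by the C7 hydroxyl (5-exo-tet), returning 23.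

2. Step 12. The hindered, electron-rich aryl ester may insert too slowly into the tethered titanacycle, the Grignard reagent may add directly to the ester, or facial selectivity at the alkene may be poor. Fallback, a tethered intramolecular variant from 21 and 9 back to 22: the methyl ester of 21 is cleaved with Me3SnOH (1,2-dichloroethane, 80 °C) to the carboxylic acid F2. F2 is esterified with the C7 hydroxyl of 9 under Yamaguchi conditions (2,4,6-trichlorobenzoyl chloride, Et3N, DMAP, toluene) to the homoallyl ester F3. Treatment of F3 with Ti(OiPr)4 and c-C5H9MgCl (Et2O, rt) should make the titanacyclopropane attack the tethered ester carbonyl intramolecularly (acyl substitution, then carbonyl addition) and return the hydroxycyclopropanol 22.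

3. Step 14. The silyl ether may fail to engage the ketone, so that direct carbonyl reduction, ionization and over-reduction of benzylic C–O bonds, or loss of facial control take over; any C8' epimer cannot close at all. Fallback, from 23 back to 24 with cyclization and reduction separated: PPTS in MeOH/HC(OMe)3 (0 °C to rt) should methanolyse the primary TBS ether to the hydroxy ketone F4. Under the same acid F4 should close to the bicyclic methyl ketal F5, and any C8' epimer funnels into the cis-fused ketal through the cyclic enol ether. Et3SiH with BF3·OEt2 (CH2Cl2, −78 °C) should then reduce the ketal through the same oxocarbenium ion, with convex-face hydride delivery, to 24.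

**Further compounds**
F1 | step 13 | (2R,3S,4R)-3-{[(tert-butyldimethylsilyl)oxy]methyl}-4-hydroxy-2-(iodomethyl)-4-[3-methoxy-4-(triisopropylsilyloxy)phenyl]-1-(aryl)butan-1-one, aryl as in 21 | O=C(c1cc(OC)c(O[C@@H]2CO[Si](C(C)(C)C)(C(C)(C)C)O[C@@H]2c2cc(OC)c(O[Si](C(C)C)(C(C)C)C(C)C)c(OC)c2)c(OC)c1)[C@H](CI)[C@@H](CO[Si](C)(C)C(C)(C)C)[C@@H](O)c1ccc(O[Si](C(C)C)(C(C)C)C(C)C)c(OC)c1
F2 | step 12 | 4-({(4R,5R)-2,2-di-tert-butyl-4-[3,5-dimethoxy-4-(triisopropylsilyloxy)phenyl]-1,3,2-dioxasilinan-5-yl}oxy)-3,5-dimethoxybenzoic acid | OC(=O)c1cc(OC)c(O[C@@H]2CO[Si](C(C)(C)C)(C(C)(C)C)O[C@@H]2c2cc(OC)c(O[Si](C(C)C)(C(C)C)C(C)C)c(OC)c2)c(OC)c1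
F3 | step 12 | (1R,2S)-2-{[(tert-butyldimethylsilyl)oxy]methyl}-1-[3-methoxy-4-(triisopropylsilyloxy)phenyl]but-3-en-1-yl ester of F2 | C=C[C@H]([C@@H](OC(=O)c1cc(OC)c(O[C@@H]2CO[Si](C(C)(C)C)(C(C)(C)C)O[C@@H]2c2cc(OC)c(O[Si](C(C)C)(C(C)C)C(C)C)c(OC)c2)c(OC)c1)c1ccc(O[Si](C(C)C)(C(C)C)C(C)C)c(OC)c1)CO[Si](C)(C)C(C)(C)C
F4 | step 14 | [(3S,4S,5R)-4-(hydroxymethyl)-5-[3-methoxy-4-(triisopropylsilyloxy)phenyl]oxolan-3-yl](aryl)methanone, aryl as in 21 | COc1cc([C@@H]2OC[C@@H](C(=O)c3cc(OC)c(O[C@@H]4CO[Si](C(C)(C)C)(C(C)(C)C)O[C@@H]4c4cc(OC)c(O[Si](C(C)C)(C(C)C)C(C)C)c(OC)c4)c(OC)c3)[C@H]2CO)ccc1O[Si](C(C)C)(C(C)C)C(C)C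
F5 | step 14 | (1R,3aS,6aS)-4-methoxy-1-[3-methoxy-4-(triisopropylsilyloxy)phenyl]-4-(aryl)tetrahydro-1H,3H-furo[3,4-c]furan, aryl as in 21, either configuration at the ketal carbon | COc1cc([C@@H]2OC[C@@H]3[C@H]2COC3(OC)c2cc(OC)c(O[C@@H]3CO[Si](C(C)(C)C)(C(C)(C)C)O[C@@H]3c3cc(OC)c(O[Si](C(C)C)(C(C)C)C(C)C)c(OC)c3)c(OC)c2)ccc1O[Si](C(C)C)(C(C)C)C(C)C
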